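## The problem

The target is a cyclohexene with three neighbouring substituted ring carbons. Numbered C1 (CH–O-acyl), C2 (CH2), C3=C4(CH3), C5 (CH bearing the exocyclic methylene C7 and its aryl ether) and C6 (CMe2), the quaternary C6 sits between the stereocentres C1 and C5. A synthesis must attach a carbon substituent to C5, an allylic carbon flanked by the fully substituted C4 and C6, and must leave the trisubstituted alkene at C3=C4 and not at C4=C5 or exocyclic to the ring. C1 (R) and C5 (S) stand 1,3 to each other across C6 with the oxygen and C7 on the same ring face, so one centre can direct the other. The (R) centre of the 2-methylbutanoate is too remote to be induced and has to be brought in as a single enantiomer. Three groups are sensitive: the ester α-centre epimerises under base, the coumarin lactone does not tolerate hydride, organometallic reagents or hard nucleophiles, and the alkene can migrate under acid. C7, once it carries a leaving group, is a β-branched primary carbon that substitutes slowly, and a free C1 alkoxide beside it would close an oxolane, so the ester has to be in place before the aryl ether is made. The feature that makes the key step possible is the cis-1,3 relationship itself: a CH2 unit bound to the C1 oxygen can reach C5 of a C4=C5 alkene and no other alkene carbon. C5 is the less substituted end of that alkene, so an oxygen-bound cationic C7 adds there, closes the five-membered ring O–C7–C5–C6–C1, and leaves a C4 cation that can relax only toward C3 or the methyl group.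

## Retrosynthesis

**C7–O(aryl).** The first cut is the alkyl–oxygen bond of the aryl ether, which divides 15 into the bromo ester 13 and umbelliferone (14). A cut on the aryl side would need substitution at an unactivated coumarin carbon, and cutting the ester first would expose a C1 hydroxyl next to an electrophilic C7. With this cut the coumarin, the part least tolerant of Lewis acids and hydride, is attached last, and 13 is a purely aliphatic compound that already holds all three stereocentres. The forward step must substitute a β-branched primary carbon with a weakly basic phenoxide, without elimination toward C5 and without touching the ester α-centre.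

**Acyl–O.** The ester of 13 is cut at the acyl–oxygen bond to give the bromo alcohol 11 and (2R)-2-methylbutanoic acid (12). The acid centre cannot be induced from the ring, so it is bought, and acylation on the carboxyl side leaves the C1–O bond alone. The ester must be in place before the substitution at C7, because the alkoxide of 11 would displace the cis bromide intramolecularly. The forward reaction is the acylation of a hindered secondary alcohol next to a quaternary carbon, under conditions that do not epimerise 12.

**C7–Br, read as ring opening.** Compound 11 is the opened form of a cyclic ether: joining C7 to the C1 oxygen leads back to the bridged oxolane 10. This removes both heteroatom functions at once and ties C1 to C5, so their relative configuration becomes a property of a ring and not of a reagent. Carrying a free C7 hydroxyl beside the C1 hydroxyl would instead require two alcohols to be told apart. Forward, the ether must be cleaved only at C7–O, as expected for an SN2 opening of an activated oxonium ion, since C1 is secondary and adjacent to C6.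

**C5–C7 and O–C7 (key disconnection).** Ether 10 is taken apart into the homoallylic alcohol 6 and formaldehyde (7, used as paraformaldehyde). Forward, the two condense to the hemiformal 8, which ionises to the oxocarbenium ion 9; the C4=C5 alkene attacks through C5 and the C4 cation gives up a C3 proton. An intermolecular hydroxymethylation of C5 would have to overcome the neighbouring quaternary carbon and choose a face, whereas the tether delivers C7 intramolecularly and to one face only. The simplification is large: 6 has one stereocentre and one ring. The forward step needs closure at C5 and not at C4, and proton loss toward C3.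

**C1–H.** Alcohol 6 is cut back to ketone 5. Its two α-carbons differ as much as they can, quaternary against methylene, which is the case where a catalytic enantioselective reduction discriminates best, and no other stereocentre interferes. This step carries the absolute configuration of the whole ring.

**Two C–CH3 bonds.** Ketone 5 loses both methyl groups at the carbon between carbonyl and alkene, giving the β,γ-unsaturated ketone 3; the monomethyl ketone 4 is passed through in the same flask. That carbon of 3 is both α to the carbonyl and allylic, so enolisation is directed there, and the second methyl group prevents the alkene from moving into conjugation. The forward reaction has to stop after two alkylations.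

**Ring from an arene.** Ketone 3 is the hydrolysis product of the enol ether 2, which is the dissolving-metal reduction product of 4-methylanisole (1). The arene supplies the six ring carbons, the C4 methyl group and, through its methoxy group, the site of the future C1 oxygen. The reduction leaves the remaining alkene where the key step needs it.

## Roads not taken

Alternative 1: The ring is cut at C5–C6 and C3–C4 into 4-methylpenta-1,3-diene A1 and 2,2,2-trifluoroethyl acrylate A2. Forward, a catalytic asymmetric Diels–Alder reaction of A1 with A2 would give 2,2,2-trifluoroethyl (1S)-2,2-dimethylcyclohex-3-ene-1-carboxylate A3.

- **Merits.** The ring, the quaternary carbon and the C5 stereocentre come from one catalytic step and two commodity chemicals, and the activated ester of A2 makes the dienophile reactive. After ester hydrolysis, halolactonisation would put oxygen on C1 on the face of C7, since a bridging five-membered lactone can only be cis. C7 arrives at the carboxyl level, so a later reduction would free it as a primary hydroxyl for a Mitsunobu etherification with umbelliferone (14).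
- **Where it is better.** It avoids displacing a β-branched bromide under base. The chosen plan can set against this only that its ester is already in place at that point and that its step count is lower.
- **Weak points.** A1 has a methyl group cis on the diene terminus, which disfavours the s-cis conformer and makes it a sluggish diene, so the asymmetric step would run on an unfavourable substrate. A3 has its alkene at C1=C2, no methyl on C4 and nothing at C3=C4. After the lactone is made, functionality must be walked round the ring by dehydrohalogenation, allylic oxidation at C4, methyl addition and reductive transposition of the alkene, which is five or more operations that create no stereocentre.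
- **Comparison.** The chosen plan starts from an arene that already has the C4 methyl and the right carbons for the alkene, and needs no such relay.

Alternative 2: The C5–C6 bond is made photochemically from a purchased terpene, (1R,5R)-verbenone A4. Irradiation of A4 would shift its CMe2 bridge from the γ-carbon to the α-carbon of the enone and give (1S,5R)-chrysanthenone A5.

- **Merits.** A5 contains the complete six-membered ring of the target with the methyl group, the C3=C4 alkene and the quaternary carbon in place. Its cyclobutanone carbonyl bridges C1 and C5 on one face, so a Baeyer–Villiger oxidation in which C1 migrates would install the C1 oxygen and leave the carbonyl carbon as C7, cis by construction.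
- **Where it is better.** On step count it is the best of all the plans: one step from A4 to the carbon skeleton, then oxidation, reduction, etherification and acylation, with no asymmetric catalysis. The chosen plan cannot match this and has to set reliability against it.
- **Weak points.** A5 is a strained β,γ-unsaturated cyclobutanone and is itself photoactive; cycloreversion of the four-membered ring and re-closure in either sense is a mechanistically open path to racemisation during the irradiation that forms it. More seriously, the Baeyer–Villiger step must move the non-allylic carbon C1, whereas migratory aptitude favours the allylic C5, which would put the oxygen on the wrong carbon. The trisubstituted alkene also competes for a peracid.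
- **Comparison.** In the chosen plan the oxygen is on C1 from the reduction step onward, so the question of which carbon receives it does not arise.

Alternative 3: The cut is C4–C5 on a preformed γ-lactone. Forward, the lithium enolate of (5R)-5-[(2Z)-3-iodobut-2-en-1-yl]-4,4-dimethyloxolan-2-one A6 would couple at C5 with the alkenyl iodide carbon C4 under Pd(PPh3)4, a zerovalent palladium catalyst. This closes the cyclohexene as a bridge across the lactone and gives (1S,5R)-2,8,8-trimethyl-6-oxabicyclo[3.2.1]oct-2-en-7-one A7.

- **Merits.** The alkenyl iodide fixes the position of the alkene and of its methyl group, so no cation has to choose how to terminate, which is the main uncertainty of the chosen key step. The bridge again enforces the cis relationship. C7 is at the carboxyl level, so reduction would give a primary hydroxyl for a Mitsunobu etherification with 14.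
- **Weak points.** A6 has a stereocentre next to a quaternary carbon and a geometrically defined trisubstituted alkenyl iodide; making it enantiopure would take a sequence about as long as the chosen route up to its key step, before any ring is formed. The enolate carbon is neopentylic, the ring to be closed is bridged, and lactone enolates are less established than ketone enolates in intramolecular alkenylation. The strong base can also dehydrohalogenate the alkenyl iodide. After A7, a reduction and the separate handling of two hydroxyls follow, so the end game is no shorter.
- **Comparison.** The chosen plan reaches the same bicyclic topology one oxidation level lower from an achiral arene. It accepts a less certain alkene placement in exchange for a much shorter approach.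

Key step: step 5

Remark on the chemistry: paraformaldehyde is entered as its monomer formaldehyde (7), (2R)-2-methylbutanoic acid (12) is assumed to be purchased as the single enantiomer, and the ring positions C1 to C7 defined above are used for every intermediate, whatever its systematic name.

Step 1
Reactants: 1 4-methylanisole
Product: 2 1-methoxy-4-methylcyclohexa-1,4-diene
Conditions: Li, liquid NH3, t-BuOH, THF, −78 → −33 °C; NH4Cl
Reagents that add atoms: none
Why: Birch reduction; both donor groups (OCH3 and CH3) end up on sp2 carbons, so protonation at the two unsubstituted positions para to each other gives the 1,4-diene with one enol ether and one trisubstituted alkene.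

Step 2
Reactants: 2 1-methoxy-4-methylcyclohexa-1,4-diene
Product: 3 4-methylcyclohex-3-en-1-one
Conditions: (CO2H)2 (0.1 equiv), H2O, MeOH, 20 °C
Reagents that add atoms: water, O
Why: Mild enol ether hydrolysis; the weak acid protonates only the electron-rich enol ether and leaves the isolated alkene out of conjugation. Any conjugated isomer would in any case enter the same dienolate in step 3.

Step 3
Reactants: 3 4-methylcyclohex-3-en-1-one
Product: 5 2,2,4-trimethylcyclohex-3-en-1-one, via 2,4-dimethylcyclohex-3-en-1-one 4 (not isolated)
Conditions: KOt-Bu (2.2 equiv), MeI (2.5 equiv), t-BuOH/THF, 0 → 20 °C
Reagents that add atoms: iodomethane, CI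
Why: Deconjugative α,α-dialkylation of an enone-type dienolate; KOt-Bu removes the proton that is both α to the carbonyl and allylic, the extended dienolate is methylated at the α-carbon, and 4 re-enolises in the same sense for the second methylation. The quaternary carbon then locks the alkene in the β,γ-position, and keeping base and halide close to two equivalents limits methylation at the other α-carbon.

Step 4
Reactants: 5 2,2,4-trimethylcyclohex-3-en-1-one
Product: 6 (1R)-2,2,4-trimethylcyclohex-3-en-1-ol
Conditions: (S)-1-methyl-3,3-diphenyltetrahydro-1H,3H-pyrrolo[1,2-c][1,3,2]oxazaborole (0.2 equiv), catecholborane, toluene, −78 → −40 °C; aq. NaOH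
Reagents that add atoms: none
Why: Corey–Bakshi–Shibata reduction; the ketone binds the ring boron anti to the quaternary α-carbon, which acts as the large group against the ring methylene, and hydride is delivered to the Si face to set the (R) centre at C1. Catecholborane at low temperature does not hydroborate the trisubstituted alkene.

Step 5
Reactants: 6 (1R)-2,2,4-trimethylcyclohex-3-en-1-ol, 7 paraformaldehyde (formaldehyde)
Product: 10 (1S,5R)-2,8,8-trimethyl-6-oxabicyclo[3.2.1]oct-2-ene, via hemiformal 8 (not isolated), via oxocarbenium ion 9 (not isolated)
Conditions: (CH2O)n, BF3·OEt2 (0.3 equiv), 4 Å MS, CH2Cl2, −20 → 20 °C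
Reagents that add atoms: none
Why: BF3 cracks paraformaldehyde, alcohol 6 adds to give hemiformal 8, and loss of hydroxide to boron leaves the O-methylene oxocarbenium ion 9; this is a Prins (oxonium-ene) cyclisation, and the closest known reaction type is the Lewis-acid oxonium-ene reaction of homoallylic alcohols with aldehydes, which gives tetrahydrofurans and bridged ethers with a transposed alkene. With the C1–O bond axial, C7 sits over C5, the less substituted alkene carbon, so C5–C7 bond formation is Markovnikov and leaves a tertiary cation at C4. The oxolane closes in a five-membered mode that is exo to the alkene and endo to the C=O+ bond, bridging the cyclohexene as a 6-oxabicyclo[3.2.1]octane. The new stereocentre at C5 is controlled by the tether alone: a two-atom O–CH2 bridge can span only the face of C5 that carries the C1 oxygen, so the 1,3-cis relationship follows from the (R) centre at C1. The step needs regioselective proton loss; C5 is a bridgehead and cannot become part of an alkene (Bredt's rule), so only the C3 and methyl protons are available, and warming with the acid present lets any exocyclic methylene isomer re-protonate and drain into the more substituted C3=C4 alkene. It also needs 9 to cyclise before the acid moves the C4=C5 bond, which is why ionisation starts at −20 °C with sieves removing the water that is released.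

Step 6
Reactants: 10 (1S,5R)-2,8,8-trimethyl-6-oxabicyclo[3.2.1]oct-2-ene
Product: 11 (1R,5S)-5-(bromomethyl)-4,6,6-trimethylcyclohex-3-en-1-ol
Conditions: Me2BBr, Et3N (0.1 equiv), CH2Cl2, 0 → 20 °C; aq. NaHCO3
Reagents that add atoms: bromodimethylborane, CB(C)Br
Why: Bromoborane ether cleavage; boron coordinates the ring oxygen and bromide opens the oxonium ion by SN2 attack at the primary C7, because the other α-carbon, C1, is secondary and adjacent to the quaternary C6. The C1–O bond is not broken, so its configuration is retained, and the amine removes traces of HBr that could add to the alkene.

Step 7
Reactants: 11 (1R,5S)-5-(bromomethyl)-4,6,6-trimethylcyclohex-3-en-1-ol, 12 (2R)-2-methylbutanoic acid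
Product: 13 (1R,5S)-5-(bromomethyl)-4,6,6-trimethylcyclohex-3-en-1-yl (2R)-2-methylbutanoate
Conditions: DCC, 4-(dimethylamino)pyridine (0.1 equiv), CH2Cl2, 0 → 20 °C, 11 used without storage
Reagents that add atoms: none
Why: Steglich esterification; the carboxyl group is activated, so C1–O is untouched and both the ring centre and the α-centre of the simple alkanoic acid are retained under these near-neutral conditions. The ester is made before the substitution because a free C1 alkoxide would displace the cis bromide and re-form 10.

Step 8
Reactants: 13 (1R,5S)-5-(bromomethyl)-4,6,6-trimethylcyclohex-3-en-1-yl (2R)-2-methylbutanoate, 14 umbelliferone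
Product: 15 (1R,5S)-4,6,6-trimethyl-5-{[(2-oxo-2H-chromen-7-yl)oxy]methyl}cyclohex-3-en-1-yl (2R)-2-methylbutanoate
Conditions: Cs2CO3, Bu4NI (0.1 equiv), DMF, 60 °C
Reagents that add atoms: none
Why: Williamson ether synthesis; the cesium phenoxide of 14, a good nucleophile but a weak base, displaces the primary bromide with iodide catalysis, which favours substitution over elimination and spares the ester α-centre and the lactone. No stereocentre takes part.

Compound list

1 | 4-methylanisole | COc1ccc(C)cc1 | starting material
2 | 1-methoxy-4-methylcyclohexa-1,4-diene | COC1=CCC(C)=CC1 | intermediate
3 | 4-methylcyclohex-3-en-1-one | CC1=CCC(=O)CC1 | intermediate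
4 | 2,4-dimethylcyclohex-3-en-1-one (racemic, not isolated) | CC1C=C(C)CCC1=O | intermediate
5 | 2,2,4-trimethylcyclohex-3-en-1-one | CC1=CC(C)(C)C(=O)CC1 | intermediate
6 | (1R)-2,2,4-trimethylcyclohex-3-en-1-ol | O[C@@H]1CCC(C)=CC1(C)C | intermediate
7 | paraformaldehyde, counted as formaldehyde | C=O | starting material
8 | {[(1R)-2,2,4-trimethylcyclohex-3-en-1-yl]oxy}methanol (hemiformal, not isolated) | OCO[C@@H]1CCC(C)=CC1(C)C | intermediate
9 | methylidene[(1R)-2,2,4-trimethylcyclohex-3-en-1-yl]oxonium (oxocarbenium ion, not isolated) | C=[O+][C@@H]1CCC(C)=CC1(C)C | intermediate
10 | (1S,5R)-2,8,8-trimethyl-6-oxabicyclo[3.2.1]oct-2-ene | C1O[C@@H]2CC=C(C)[C@H]1C2(C)C | intermediate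
11 | (1R,5S)-5-(bromomethyl)-4,6,6-trimethylcyclohex-3-en-1-ol | O[C@@H]1CC=C(C)[C@H](CBr)C1(C)C | intermediate
12 | (2R)-2-methylbutanoic acid | CC[C@@H](C)C(=O)O | starting material
13 | (1R,5S)-5-(bromomethyl)-4,6,6-trimethylcyclohex-3-en-1-yl (2R)-2-methylbutanoate | CC[C@@H](C)C(=O)O[C@@H]1CC=C(C)[C@H](CBr)C1(C)C | intermediate
14 | umbelliferone (7-hydroxy-2H-chromen-2-one) | O=c1ccc2ccc(O)cc2o1 | starting material
15 | (1R,5S)-4,6,6-trimethyl-5-{[(2-oxo-2H-chromen-7-yl)oxy]methyl}cyclohex-3-en-1-yl (2R)-2-methylbutanoate | CC[C@@H](C)C(=O)O[C@@H]1CC=C(C)[C@H](COc2ccc3ccc(=O)oc3c2)C1(C)C | target

Total step count: 8. Longest linear sequence: 8 steps, from 4-methylanisole (1) to 15.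

Least certain steps

**Step 5 (key step).** The most likely failure is acid-mediated migration of the C4=C5 double bond before the ring closes; the tether can then close on C3 and give the regioisomeric bridge. The closure is endo to the C=O+ bond in a bridged transition state, where orbital overlap is poor, so it may be slow enough to leave time for that migration and for intermolecular Prins reactions of formaldehyde. The cation may also terminate by loss of a methyl proton or by fluoride capture. The fallback installs and ionises the tether separately under aprotic conditions and separates cation capture from alkene formation. It sets out from 6 and returns at 10. Alcohol 6 would be converted with chloromethyl methyl ether and i-Pr2NEt into (4R)-4-(methoxymethoxy)-1,3,3-trimethylcyclohex-1-ene F1. SnCl4 in CH2Cl2 at −78 °C would ionise the acetal at the methoxy oxygen, and the same cyclisation would be terminated by chloride capture to give (1S,5R)-2-chloro-2,8,8-trimethyl-6-oxabicyclo[3.2.1]octane F2 as either C2 epimer. Dehydrochlorination with LiBr and Li2CO3 in hot DMF passes through the tertiary cation and favours the more substituted alkene; if needed, equilibration with catalytic 4-methylbenzenesulfonic acid would complete the return to 10.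

**Step 8.** Substitution at the β-branched C7 may be slow, and forcing it could bring on loss of HBr toward the allylic C5 and erosion of the ester α-centre by base. The fallback re-orders the end game so that the substitution runs on a base-stable substrate and the ester is made last. It sets out from 11 and returns at 15. Bromo alcohol 11 would be silylated (TBSOTf, 2,6-lutidine) to tert-butyl{[(1R,5S)-5-(bromomethyl)-4,6,6-trimethylcyclohex-3-en-1-yl]oxy}dimethylsilane F3, which cannot re-close and has no epimerisable centre. The displacement by 14 could then be driven with preformed cesium phenoxide at higher temperature to give 7-{[(1S,5R)-5-{[tert-butyl(dimethyl)silyl]oxy}-2,6,6-trimethylcyclohex-2-en-1-yl]methoxy}-2H-chromen-2-one F4. HF·pyridine would free 7-{[(1S,5R)-5-hydroxy-2,6,6-trimethylcyclohex-2-en-1-yl]methoxy}-2H-chromen-2-one F5, and esterification with 12 under the conditions of step 7 would give 15.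

**Step 6.** The likely failures are addition of HBr to the trisubstituted alkene, or migration of that alkene, if the reagent releases acid, and sluggish opening because the ether oxygen is shielded by the quaternary carbon. In addition, the bromo alcohol may slowly re-close to the ether on standing before it is acylated. The fallback is an acylative ether cleavage that merges steps 6 and 7. It sets out from 10 and returns at 13. Acid 12 would be converted with (COBr)2 into (2R)-2-methylbutanoyl bromide F6. With catalytic ZnBr2 in CH2Cl2 this would acylate the ring oxygen of 10, and bromide would open the acyloxonium ion at the primary C7, giving 13 directly with the C1–O bond intact.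

**Step 4.** Enantioface discrimination may be insufficient, because both α-carbons are sp3 and the small group is a ring methylene and not a methyl group. The fallback is a classical resolution. It sets out from 5 and returns at 6. NaBH4 would give racemic 2,2,4-trimethylcyclohex-3-en-1-ol F7. Esterification with (2S)-2-methoxy-2-phenylacetic acid (DCC, 4-(dimethylamino)pyridine) would give (1R)-2,2,4-trimethylcyclohex-3-en-1-yl (2S)-2-methoxy-2-phenylacetate F8 together with its diastereomer (1S)-2,2,4-trimethylcyclohex-3-en-1-yl (2S)-2-methoxy-2-phenylacetate F9, which would be removed by chromatography or crystallisation. Reductive cleavage of F8 with LiAlH4 would release 6.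

Further compounds

F1 | step 5 | (4R)-4-(methoxymethoxy)-1,3,3-trimethylcyclohex-1-ene | COCO[C@@H]1CCC(C)=CC1(C)C
F2 | step 5 | (1S,5R)-2-chloro-2,8,8-trimethyl-6-oxabicyclo[3.2.1]octane (either C2 epimer) | C1O[C@@H]2CCC(C)(Cl)[C@H]1C2(C)C
F3 | step 8 | tert-butyl{[(1R,5S)-5-(bromomethyl)-4,6,6-trimethylcyclohex-3-en-1-yl]oxy}dimethylsilane | CC(C)(C)[Si](C)(C)O[C@@H]1CC=C(C)[C@H](CBr)C1(C)C
F4 | step 8 | 7-{[(1S,5R)-5-{[tert-butyl(dimethyl)silyl]oxy}-2,6,6-trimethylcyclohex-2-en-1-yl]methoxy}-2H-chromen-2-one | CC(C)(C)[Si](C)(C)O[C@@H]1CC=C(C)[C@H](COc2ccc3ccc(=O)oc3c2)C1(C)C
F5 | step 8 | 7-{[(1S,5R)-5-hydroxy-2,6,6-trimethylcyclohex-2-en-1-yl]methoxy}-2H-chromen-2-one | O[C@@H]1CC=C(C)[C@H](COc2ccc3ccc(=O)oc3c2)C1(C)C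
F6 | step 6 | (2R)-2-methylbutanoyl bromide | CC[C@@H](C)C(=O)Br
F7 | step 4 | rac-2,2,4-trimethylcyclohex-3-en-1-ol | CC1=CC(C)(C)C(O)CC1
F8 | step 4 | (1R)-2,2,4-trimethylcyclohex-3-en-1-yl (2S)-2-methoxy-2-phenylacetate | CO[C@@H](c1ccccc1)C(=O)O[C@@H]1CCC(C)=CC1(C)C
F9 | step 4 | (1S)-2,2,4-trimethylcyclohex-3-en-1-yl (2S)-2-methoxy-2-phenylacetate | CO[C@@H](c1ccccc1)C(=O)O[C@H]1CCC(C)=CC1(C)C
A1 | alternative 1 | 4-methylpenta-1,3-diene | CC(C)=CC=C
A2 | alternative 1 | 2,2,2-trifluoroethyl acrylate | C=CC(=O)OCC(F)(F)F
A3 | alternative 1 | 2,2,2-trifluoroethyl (1S)-2,2-dimethylcyclohex-3-ene-1-carboxylate | O=C(OCC(F)(F)F)[C@H]1CCC=CC1(C)C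
A4 | alternative 2 | (1R,5R)-verbenone | CC1=CC(=O)[C@@H]2C[C@H]1C2(C)C
A5 | alternative 2 | (1S,5R)-chrysanthenone | O=C2[C@@H]1CC=C(C)[C@H]2C1(C)C
A6 | alternative 3 | (5R)-5-[(2Z)-3-iodobut-2-en-1-yl]-4,4-dimethyloxolan-2-one | O=C1CC(C)(C)[C@@H](C/C=C(/C)I)O1
A7 | alternative 3 | (1S,5R)-2,8,8-trimethyl-6-oxabicyclo[3.2.1]oct-2-en-7-one | O=C1O[C@@H]2CC=C(C)[C@H]1C2(C)C
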